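**Plan**

u1 is the 3-linked 5-hydroxy-7,4'-dimethoxyflavone half and u2 is the 6-linked apigenin half.

1. Retrosynthesis: first the u1 5-O-methyl and u2 4'-O-benzyl ethers are cut; then ring A of u2 is opened across C5–C6 and C7–C8, giving a flavone-3-acetate (u1 plus C6 and C7 of u2) and a 2-methyl-4-pyranone-3-carbonyl chloride (O1, C2–C4, C4a, C5, C8, C8a of u2).
2. Enabling feature: ring A of u2 is a phloroglucinol that carries C3 of u1 on C6, between the C5 and C7 hydroxyls. This is the pattern left when a CH2–CO2Me unit (C6, C7) is condensed onto a 3-acyl-2-methyl-4-pyranone.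
3. Forward order: ring C of u1 by Baker–Venkataraman rearrangement and cyclodehydration (steps 1–4); the pyranone of u2 by C-acylation and 6-endo-dig closure (steps 5–8); ring A of u2 last, by a one-pot Claisen–Dieckmann benzannulation (step 9); deprotection (step 10).
4. Stereochemistry: the target has no stereocentre, so none has to be set.

Key step: step 9

Remark: the target SMILES gives no descriptor for the biaryl axis C3(u1)–C6(u2). It is taken as configurationally unspecified and is made without axial control.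

**Route**

Step 1
Reactants: 1 1,3,5-trimethoxybenzene; 2 methyl 4-chloro-4-oxobutanoate
Product: 3 methyl 4-oxo-4-(2,4,6-trimethoxyphenyl)butanoate
Conditions: AlCl3, CH2Cl2, 0 °C → rt
Reagents that add atoms: none
Why: Friedel–Crafts acylation of the symmetrical, strongly activated arene can give only one regioisomer, and the methyl ester is inert to AlCl3 at this temperature.

Step 2
Reactants: 3 methyl 4-oxo-4-(2,4,6-trimethoxyphenyl)butanoate
Product: 4 methyl 4-(2-hydroxy-4,6-dimethoxyphenyl)-4-oxobutanoate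
Conditions: BCl3 (1.2 equiv), CH2Cl2, −78 → 0 °C; aq. work-up
Reagents that add atoms: none
Why: Chelation-controlled demethylation, in which BCl3 bound to the ketone cleaves one ortho methyl ether only, and the resulting boron chelate shields the second ortho ether while the para ether and the ester stay intact.

Step 3
Reactants: 4 methyl 4-(2-hydroxy-4,6-dimethoxyphenyl)-4-oxobutanoate; 5 4-methoxybenzoyl chloride
Product: 6 3,5-dimethoxy-2-(4-methoxy-4-oxobutanoyl)phenyl 4-methoxybenzoate
Conditions: pyridine, DMAP (cat.), rt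
Reagents that add atoms: none
Why: DMAP-catalysed acyl transfer esterifies the hydrogen-bonded phenol, the standard first stage of a Baker–Venkataraman sequence.

Step 4
Reactants: 6 3,5-dimethoxy-2-(4-methoxy-4-oxobutanoyl)phenyl 4-methoxybenzoate
Product: 8 methyl 2-[5,7-dimethoxy-2-(4-methoxyphenyl)-4-oxo-4H-chromen-3-yl]acetate, via 1,3-diketone 7 (not isolated)
Conditions: LiN(SiMe3)2 (3 equiv), THF, −78 → 0 °C; aq. HCl; then H2SO4 (cat.), MeOH, 65 °C
Reagents that add atoms: none
Why: Baker–Venkataraman rearrangement, in which the ketone enolate (its CH2 is more acidic than the ester CH2) takes the aroyl group from the phenol oxygen, followed by acid-catalysed cyclodehydration of the 2-substituted 1,3-diketone to ring C of u1 with the acetate chain at C3; methanol as solvent keeps the methyl ester and reverses any lactonisation of the enol onto it.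

Step 5
Reactants: 9 1-(benzyloxy)-4-ethynylbenzene
Product: 10 3-[4-(benzyloxy)phenyl]prop-2-ynoic acid
Conditions: n-BuLi, THF, −78 °C; CO2; aq. HCl
Reagents that add atoms: carbon dioxide, O=C=O
Why: Carboxylation of the lithium acetylide is a standard route to arylpropiolic acids, and the benzyl ether is inert to n-BuLi at −78 °C.

Step 6
Reactants: 10 3-[4-(benzyloxy)phenyl]prop-2-ynoic acid; 11 tert-butyl acetoacetate
Product: 14 tert-butyl 6-[4-(benzyloxy)phenyl]-2-methyl-4-oxo-4H-pyran-3-carboxylate, via ynoyl chloride 12 (not isolated), via alkynyl diketo ester 13 (not isolated)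
Conditions: (COCl)2, DMF (cat.), CH2Cl2, 0 °C → rt, evaporate; then 11, MgCl2, Et3N, MeCN–CH2Cl2, 0 °C → rt
Reagents that add atoms: none
Why: Soft enolisation with MgCl2/Et3N gives the chelated magnesium enolate of 11, which is C-acylated by the ynoyl chloride, and the acetyl enol oxygen of 13 then adds 6-endo-dig to the ynone (oxa-Michael) to give the 4-pyranone, a long-known route to 3-acyl-4-pyranones; the tert-butyl ester is chosen so that acid can later remove it without exposing the pyranone to hydroxide.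

Step 7
Reactants: 14 tert-butyl 6-[4-(benzyloxy)phenyl]-2-methyl-4-oxo-4H-pyran-3-carboxylate
Product: 15 6-[4-(benzyloxy)phenyl]-2-methyl-4-oxo-4H-pyran-3-carboxylic acid
Conditions: CF3CO2H, CH2Cl2, rt
Reagents that add atoms: none
Why: Acidolysis of the tert-butyl ester with loss of isobutene leaves the aryl benzyl ether and the pyranone intact, and the acid should not decarboxylate easily because its α-carbon is part of the ring double bond.

Step 8
Reactants: 15 6-[4-(benzyloxy)phenyl]-2-methyl-4-oxo-4H-pyran-3-carboxylic acid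
Product: 16 6-[4-(benzyloxy)phenyl]-2-methyl-4-oxo-4H-pyran-3-carbonyl chloride
Conditions: (COCl)2, DMF (cat.), CH2Cl2, 0 °C → rt; evaporate, use crude
Reagents that add atoms: oxalyl chloride, O=C(Cl)C(Cl)=O
Why: Vilsmeier-catalysed conversion of the acid to its chloride under mild, non-basic conditions, as used for the related chromone-3-carboxylic acids; the chloride is taken on at once to avoid hydrolysis.

Step 9
Reactants: 8 methyl 2-[5,7-dimethoxy-2-(4-methoxyphenyl)-4-oxo-4H-chromen-3-yl]acetate; 16 6-[4-(benzyloxy)phenyl]-2-methyl-4-oxo-4H-pyran-3-carbonyl chloride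
Product: 18 3-{2-[4-(benzyloxy)phenyl]-5,7-dihydroxy-4-oxo-4H-chromen-6-yl}-5,7-dimethoxy-2-(4-methoxyphenyl)-4H-chromen-4-one, via β-keto ester 17 (not isolated)
Conditions: 8, LiN(SiMe3)2 (2.1 equiv), THF, −78 °C; 16 (1.05 equiv), −78 → −40 °C; LiN(SiMe3)2 (2.5 equiv), DMPU, −78 °C → rt (40 °C if needed); aq. HCl
Reagents that add atoms: none
Why: Proposed new method: at −78 °C the lithium enolate of 8 is C-acylated by 16, the most reactive electrophile in the flask, which forms C5–C6 of u2 and gives 17, held as its enolate by the second equivalent of base. The further LiN(SiMe3)2 then removes a proton from the pyranone 2-methyl group, which is vinylogously acidic through the C4 carbonyl, and the dienolate carbon adds to the ester carbonyl in a 6-(enolendo)-exo-trig Dieckmann closure (C7–C8 of u2); methoxide leaves and the ring enolises twice to the aromatic 5,7-diol, formed as its dilithium salt. The closest known reaction types are the Claisen–Dieckmann annulation of ortho-toluate anions to naphthalene-1,3-diols and the Claisen cyclisation of poly-β-carbonyl esters to acylphloroglucinols, neither of which has been run on a 2-methyl-4-pyranone-3-carbonyl unit. The 6- versus 8-linkage question cannot arise, because the heterocycle of u2 (O1, C2, C3, C4) exists before ring A is made and the acetate carbon that carries u1 can only become C6. The step needs C- over O-acylation (lithium enolate, low temperature, a hindered silylamide that is slow to attack the acid chloride), the base for the lateral deprotonation added only once 16 is consumed, and attack at the ester in preference to conjugate opening of the pyranone, which the six-membered closure and its irreversible aromatisation should secure; DMPU and warming are there to loosen the lithium chelate of 17 so that the ester can turn toward the methyl carbanion. No stereocentre is formed.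

Step 10
Reactants: 18 3-{2-[4-(benzyloxy)phenyl]-5,7-dihydroxy-4-oxo-4H-chromen-6-yl}-5,7-dimethoxy-2-(4-methoxyphenyl)-4H-chromen-4-one
Product: 19 3-[5,7-dihydroxy-2-(4-hydroxyphenyl)-4-oxo-4H-chromen-6-yl]-5-hydroxy-7-methoxy-2-(4-methoxyphenyl)-4H-chromen-4-one
Conditions: BCl3 (excess), pentamethylbenzene, CH2Cl2, −78 °C → rt; MeOH, aq. work-up
Reagents that add atoms: none
Why: BCl3 cleaves the aryl benzyl ether at low temperature while pentamethylbenzene traps the benzyl cation (Friedel–Crafts), and on warming it removes only the methyl ether peri to the u1 carbonyl by chelation-assisted demethylation, leaving the 7- and 4'-methyl ethers in place.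

**Compound list**

1 | 1,3,5-trimethoxybenzene | COc1cc(OC)cc(OC)c1 | starting material
2 | methyl 4-chloro-4-oxobutanoate | COC(=O)CCC(Cl)=O | starting material
3 | methyl 4-oxo-4-(2,4,6-trimethoxyphenyl)butanoate | COC(=O)CCC(=O)c1c(OC)cc(OC)cc1OC | intermediate
4 | methyl 4-(2-hydroxy-4,6-dimethoxyphenyl)-4-oxobutanoate | COC(=O)CCC(=O)c1c(O)cc(OC)cc1OC | intermediate
5 | 4-methoxybenzoyl chloride | COc1ccc(C(Cl)=O)cc1 | starting material
6 | 3,5-dimethoxy-2-(4-methoxy-4-oxobutanoyl)phenyl 4-methoxybenzoate | COC(=O)CCC(=O)c1c(OC(=O)c2ccc(OC)cc2)cc(OC)cc1OC | intermediate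
7 | methyl 3-(2-hydroxy-4,6-dimethoxybenzoyl)-4-(4-methoxyphenyl)-4-oxobutanoate (racemic, enolisable 1,3-diketone) | COC(=O)CC(C(=O)c1ccc(OC)cc1)C(=O)c1c(O)cc(OC)cc1OC | intermediate (not isolated)
8 | methyl 2-[5,7-dimethoxy-2-(4-methoxyphenyl)-4-oxo-4H-chromen-3-yl]acetate | COC(=O)Cc1c(-c2ccc(OC)cc2)oc2cc(OC)cc(OC)c2c1=O | intermediate
9 | 1-(benzyloxy)-4-ethynylbenzene | C#Cc1ccc(OCc2ccccc2)cc1 | starting material
10 | 3-[4-(benzyloxy)phenyl]prop-2-ynoic acid | OC(=O)C#Cc1ccc(OCc2ccccc2)cc1 | intermediate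
11 | tert-butyl acetoacetate (tert-butyl 3-oxobutanoate) | CC(=O)CC(=O)OC(C)(C)C | starting material
12 | 3-[4-(benzyloxy)phenyl]prop-2-ynoyl chloride | O=C(Cl)C#Cc1ccc(OCc2ccccc2)cc1 | intermediate (not isolated)
13 | tert-butyl 2-acetyl-5-[4-(benzyloxy)phenyl]-3-oxopent-4-ynoate (racemic, enolised) | CC(=O)C(C(=O)OC(C)(C)C)C(=O)C#Cc1ccc(OCc2ccccc2)cc1 | intermediate (not isolated)
14 | tert-butyl 6-[4-(benzyloxy)phenyl]-2-methyl-4-oxo-4H-pyran-3-carboxylate | Cc1oc(-c2ccc(OCc3ccccc3)cc2)cc(=O)c1C(=O)OC(C)(C)C | intermediate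
15 | 6-[4-(benzyloxy)phenyl]-2-methyl-4-oxo-4H-pyran-3-carboxylic acid | Cc1oc(-c2ccc(OCc3ccccc3)cc2)cc(=O)c1C(=O)O | intermediate
16 | 6-[4-(benzyloxy)phenyl]-2-methyl-4-oxo-4H-pyran-3-carbonyl chloride | Cc1oc(-c2ccc(OCc3ccccc3)cc2)cc(=O)c1C(Cl)=O | intermediate
17 | methyl 3-{6-[4-(benzyloxy)phenyl]-2-methyl-4-oxo-4H-pyran-3-yl}-2-[5,7-dimethoxy-2-(4-methoxyphenyl)-4-oxo-4H-chromen-3-yl]-3-oxopropanoate (racemic at C2, present as its enolate) | COC(=O)C(c1c(-c2ccc(OC)cc2)oc2cc(OC)cc(OC)c2c1=O)C(=O)c1c(C)oc(-c2ccc(OCc3ccccc3)cc2)cc1=O | intermediate (not isolated)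
18 | 3-{2-[4-(benzyloxy)phenyl]-5,7-dihydroxy-4-oxo-4H-chromen-6-yl}-5,7-dimethoxy-2-(4-methoxyphenyl)-4H-chromen-4-one | COc1ccc(-c2oc3cc(OC)cc(OC)c3c(=O)c2-c2c(O)cc3oc(-c4ccc(OCc5ccccc5)cc4)cc(=O)c3c2O)cc1 | intermediate
19 | 3-[5,7-dihydroxy-2-(4-hydroxyphenyl)-4-oxo-4H-chromen-6-yl]-5-hydroxy-7-methoxy-2-(4-methoxyphenyl)-4H-chromen-4-one (CNP0273448.0) | COc1ccc(-c2oc3cc(OC)cc(O)c3c(=O)c2-c2c(O)cc3oc(-c4ccc(O)cc4)cc(=O)c3c2O)cc1 | target

**Count**

Total steps: 10. Longest linear sequence: 6 steps (steps 1, 2, 3, 4, 9, 10, or equally steps 5, 6, 7, 8, 9, 10).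

**Steps most likely to fail**

Step 9 (proposed new method). The acid chloride may be consumed by O-acylation of the enolate or by the silylamide instead of C-acylation. The ring closure may also stall, because the ester carbonyl of 17 is deactivated as part of a chelated enolate and is turned away from the pyranone methyl carbanion, or the carbanion may open the pyranone by conjugate addition.

The fallback makes the C3(u1)–C6(u2) bond by Suzuki–Miyaura coupling of two preformed flavones, using known chemistry only. It sets out from 1 for the u1 half and returns at 19.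
- u1 half: purchased 3-(4-methoxyphenyl)prop-2-ynoic acid and (COCl)2 give 3-(4-methoxyphenyl)prop-2-ynoyl chloride F1. Friedel–Crafts acylation of 1 with it (AlCl3, CH2Cl2, 0 °C) should give 3-(4-methoxyphenyl)-1-(2,4,6-trimethoxyphenyl)prop-2-yn-1-one F2. ICl (CH2Cl2, −78 °C → rt) should close F2 by 6-endo iodocyclisation, with loss of one ortho methyl group, to 3-iodo-5,7-dimethoxy-2-(4-methoxyphenyl)-4H-chromen-4-one F3.
- u2 half: purchased apigenin is perbenzylated (BnBr, K2CO3, DMF, 80 °C) to 5,7-bis(benzyloxy)-2-[4-(benzyloxy)phenyl]-4H-chromen-4-one F4. Iodination at C6 (BnMe3N·ICl2, CaCO3, CH2Cl2–MeOH, a reagent known to favour C6 over C8 in 5,7-dialkoxyflavones) gives 5,7-bis(benzyloxy)-2-[4-(benzyloxy)phenyl]-6-iodo-4H-chromen-4-one F5. Miyaura borylation (B2pin2, PdCl2(dppf), KOAc, dioxane, 90 °C) gives 5,7-bis(benzyloxy)-2-[4-(benzyloxy)phenyl]-6-(4,4,5,5-tetramethyl-1,3,2-dioxaborolan-2-yl)-4H-chromen-4-one F6.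
- Coupling and deprotection: F3 and F6 (Pd(OAc)2, SPhos, K3PO4, toluene–water, 100 °C) should give 3-{5,7-bis(benzyloxy)-2-[4-(benzyloxy)phenyl]-4-oxo-4H-chromen-6-yl}-5,7-dimethoxy-2-(4-methoxyphenyl)-4H-chromen-4-one F7. BCl3 with pentamethylbenzene, as in step 10, then removes the three benzyl groups and the chelated methyl ether of u1 and delivers 19.

Step 6. The acetoacetate may be acylated on oxygen, chloride may add across the triple bond of the ynoyl chloride, or the enol may close 5-exo onto the ynone to a furanone instead of 6-endo.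

The fallback builds the same pyranone by [4+2] cycloaddition of an aroylketene with an enamine. It sets out from 11 and returns at 14.
- Condensation of 11 with pyrrolidine (toluene, water removal) gives tert-butyl (E)-3-(pyrrolidin-1-yl)but-2-enoate F8.
- Purchased 4-(benzyloxy)benzoyl chloride and Meldrum's acid (pyridine, CH2Cl2, 0 °C) give 5-{[4-(benzyloxy)phenyl](hydroxy)methylidene}-2,2-dimethyl-1,3-dioxane-4,6-dione F9.
- Heating F9 with F8 in toluene (110 °C) releases [4-(benzyloxy)benzoyl]ketene F10. Its acyl-ketene oxadiene should add across the enamine double bond, and loss of pyrrolidine from the adduct gives 14 with the aryl group at C6, the methyl at C2 and the ester at C3.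

Step 10. The released benzyl cation may be transferred to the nucleophilic C8 of the phloroglucinol ring of u2, and cleavage of the chelated methyl ether may be incomplete or may spread to the 7- and 4'-methyl ethers.

The fallback separates the two ether cleavages. It sets out from 18 and returns at 19.
- Hydrogenolysis (H2, Pd/C, EtOAc–MeOH, rt) removes the benzyl group with no cation involved and gives 3-[5,7-dihydroxy-2-(4-hydroxyphenyl)-4-oxo-4H-chromen-6-yl]-5,7-dimethoxy-2-(4-methoxyphenyl)-4H-chromen-4-one F11.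
- AlCl3 in MeCN at reflux, a standard reagent for selective 5-O-demethylation of polymethoxyflavones, then cleaves only the peri methyl ether of u1 to give 19.

**Further compounds**

F1 | step 9 | 3-(4-methoxyphenyl)prop-2-ynoyl chloride | COc1ccc(C#CC(Cl)=O)cc1
F2 | step 9 | 3-(4-methoxyphenyl)-1-(2,4,6-trimethoxyphenyl)prop-2-yn-1-one | COc1ccc(C#CC(=O)c2c(OC)cc(OC)cc2OC)cc1
F3 | step 9 | 3-iodo-5,7-dimethoxy-2-(4-methoxyphenyl)-4H-chromen-4-one | COc1ccc(-c2oc3cc(OC)cc(OC)c3c(=O)c2I)cc1
F4 | step 9 | 5,7-bis(benzyloxy)-2-[4-(benzyloxy)phenyl]-4H-chromen-4-one | O=c1cc(-c2ccc(OCc3ccccc3)cc2)oc2cc(OCc3ccccc3)cc(OCc3ccccc3)c12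
F5 | step 9 | 5,7-bis(benzyloxy)-2-[4-(benzyloxy)phenyl]-6-iodo-4H-chromen-4-one | O=c1cc(-c2ccc(OCc3ccccc3)cc2)oc2cc(OCc3ccccc3)c(I)c(OCc3ccccc3)c12
F6 | step 9 | 5,7-bis(benzyloxy)-2-[4-(benzyloxy)phenyl]-6-(4,4,5,5-tetramethyl-1,3,2-dioxaborolan-2-yl)-4H-chromen-4-one | O=c1cc(-c2ccc(OCc3ccccc3)cc2)oc2cc(OCc3ccccc3)c(B3OC(C)(C)C(C)(C)O3)c(OCc3ccccc3)c12
F7 | step 9 | 3-{5,7-bis(benzyloxy)-2-[4-(benzyloxy)phenyl]-4-oxo-4H-chromen-6-yl}-5,7-dimethoxy-2-(4-methoxyphenyl)-4H-chromen-4-one | COc1ccc(-c2oc3cc(OC)cc(OC)c3c(=O)c2-c2c(OCc3ccccc3)cc3oc(-c4ccc(OCc5ccccc5)cc4)cc(=O)c3c2OCc2ccccc2)cc1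
F8 | step 6 | tert-butyl (E)-3-(pyrrolidin-1-yl)but-2-enoate | C/C(=C\C(=O)OC(C)(C)C)N1CCCC1
F9 | step 6 | 5-{[4-(benzyloxy)phenyl](hydroxy)methylidene}-2,2-dimethyl-1,3-dioxane-4,6-dione | CC1(C)OC(=O)C(=C(O)c2ccc(OCc3ccccc3)cc2)C(=O)O1
F10 | step 6 | [4-(benzyloxy)benzoyl]ketene | O=C=CC(=O)c1ccc(OCc2ccccc2)cc1
F11 | step 10 | 3-[5,7-dihydroxy-2-(4-hydroxyphenyl)-4-oxo-4H-chromen-6-yl]-5,7-dimethoxy-2-(4-methoxyphenyl)-4H-chromen-4-one | COc1ccc(-c2oc3cc(OC)cc(OC)c3c(=O)c2-c2c(O)cc3oc(-c4ccc(O)cc4)cc(=O)c3c2O)cc1
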